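## Retrosynthetic overview
1. C2=CH2 ⇒ C2=O. The exocyclic enol ether is sensitive to acid and to Br+, so it is made last, by methylenation of a fully halogenated δ-lactone.
2. C3'–Br/C4'–Cl ⇒ cyclohexene. This is an anti BrCl addition followed by a diaxial→diequatorial halogen interchange, done after the oxane ring is closed.
3. Key disconnection: O1–C6, formed together with C5–Br, by 6-endo bromolactonisation of a prenylated tertiary α-hydroxy acid.
4. α-Hydroxy acid ⇒ 1,2-diol ⇒ 2,2-disubstituted epoxy alcohol + isobutenyl Grignard reagent. The epoxide ⇒ Sharpless epoxidation of limonen-10-ol ⇒ (S)-limonene.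
5. Ring order: the carbocycle is bought with limonene. The oxane is the only ring formed (step 5).

Assumption: the SMILES is read as (3R,5R) in the oxane (OH cis to Br) and (1S,3S,4S) in the cyclohexane (side chain, Br and Cl equatorial, CH3 axial); primed locants refer to the cyclohexane ring.

## Route

Step 1
Reactants: 1 (S)-(−)-limonene
Product: 4 2-[(1S)-4-methylcyclohex-3-en-1-yl]prop-2-en-1-ol, via allyllithium 2 (not isolated), via allylboronate 3 (not isolated)
Conditions: n-BuLi, TMEDA, hexane, rt, 16 h; B(OMe)3, THF, −78 °C to rt; H2O2 (30%), NaOH aq, 0 °C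
Reagents that add atoms: n-butyllithium CCCC[Li]; trimethyl borate COB(OC)OC; hydrogen peroxide OO
Why: Allylic metalation followed by borylation and boronate oxidation: n-BuLi·TMEDA deprotonates only the isopropenyl methyl group, the resulting 2-substituted allyl anion has two identical CH2 ends so no regioisomer can form, and neither the ring alkene nor the C1' stereocentre from limonene is touched.

Step 2
Reactants: 4 2-[(1S)-4-methylcyclohex-3-en-1-yl]prop-2-en-1-ol
Product: 5 [(2R)-2-[(1S)-4-methylcyclohex-3-en-1-yl]oxiran-2-yl]methanol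
Conditions: Ti(OiPr)4 (10 mol%), D-(−)-diethyl tartrate (12 mol%), t-BuOOH, 4 Å MS, CH2Cl2, −20 °C
Reagents that add atoms: tert-butyl hydroperoxide CC(C)(C)OO
Why: Sharpless asymmetric epoxidation: only the allylic-alcohol alkene is bound and oxidised by the titanium tartrate peroxide complex, and D-(−)-tartrate delivers oxygen to the face that makes the quaternary epoxide carbon R (reagent control, because the neighbouring ring stereocentre is nearly symmetric), which fixes the future C3 carbinol.

Step 3
Reactants: 5 [(2R)-2-[(1S)-4-methylcyclohex-3-en-1-yl]oxiran-2-yl]methanol; 6 2-methylprop-1-enylmagnesium bromide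
Product: 7 (2R)-5-methyl-2-[(1S)-4-methylcyclohex-3-en-1-yl]hex-4-ene-1,2-diol
Conditions: 6 (3 equiv), CuI (10 mol%), THF, −30 to 0 °C; then H2O
Reagents that add atoms: none
Why: Copper-catalysed SN2 opening of a 2,2-disubstituted epoxide by an alkenyl Grignard reagent occurs only at the free CH2 end, which turns the isobutenyl group into the prenyl chain and leaves the quaternary C–O bond, and hence the R configuration, intact.

Step 4
Reactants: 7 (2R)-5-methyl-2-[(1S)-4-methylcyclohex-3-en-1-yl]hex-4-ene-1,2-diol
Product: 9 (2R)-2-hydroxy-5-methyl-2-[(1S)-4-methylcyclohex-3-en-1-yl]hex-4-enoic acid, via hydroxy aldehyde 8 (not isolated)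
Conditions: 2,2,6,6-tetramethylpiperidine-1-oxyl (TEMPO, 7 mol%), NaClO2 (2 equiv), NaOCl (2 mol%), MeCN/phosphate buffer pH 6.7, 35 °C
Reagents that add atoms: sodium chlorite [Na+].[O-]Cl=O
Why: Nitroxyl/chlorite oxidation (Anelli–Zhao type with a Pinnick-type second stage) acts only on the primary alcohol, runs through aldehyde 8 to the acid without glycol cleavage, cannot touch the tertiary carbinol, and spares the trisubstituted alkenes because hypochlorite is kept at a catalytic level.

Step 5
Reactants: 9 (2R)-2-hydroxy-5-methyl-2-[(1S)-4-methylcyclohex-3-en-1-yl]hex-4-enoic acid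
Product: 10 (3R,5R)-5-bromo-3-hydroxy-6,6-dimethyl-3-[(1S)-4-methylcyclohex-3-en-1-yl]oxan-2-one
Conditions: Zn(OPiv)2 (20 mol%), NBS (1.05 equiv), 4 Å MS, CH2Cl2/toluene 1:1, −40 °C, dark
Reagents that add atoms: N-bromosuccinimide O=C1CCC(=O)N1Br
Why: Proposed new method: zinc-chelate-templated 6-endo bromolactonisation, in which divalent zinc binds the α-hydroxy carboxylate as a flat five-membered chelate that (a) holds the C3–OH in the carboxylate plane, so that in the chair-like transition state OH is pseudo-equatorial and the cyclohexenyl group pseudo-axial, (b) ties up the tertiary OH and so shuts off 5-endo ether formation, and (c) leaves the distal carboxylate oxygen free to attack the tertiary (Markovnikov) end of the reversibly formed prenyl bromonium ion anti to bromine, so that Br ends up equatorial and cis to OH (5R), while the ring alkene has no internal nucleophile and gives its Br+ back; the closest known reaction types are the 6-endo halolactonisation of 5-methylhex-4-enoic acids and zinc-carboxylate-catalysed iodolactonisation.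

Step 6
Reactants: 10 (3R,5R)-5-bromo-3-hydroxy-6,6-dimethyl-3-[(1S)-4-methylcyclohex-3-en-1-yl]oxan-2-one
Product: 12 (3R,5R)-5-bromo-3-[(1S,3S,4S)-3-bromo-4-chloro-4-methylcyclohexyl]-3-hydroxy-6,6-dimethyloxan-2-one, via diaxial bromochloride 11 (not isolated)
Conditions: Bu4N[BrCl2] (1.1 equiv), CH2Cl2, −20 °C; then MeNO2, 70 °C; chromatography
Reagents that add atoms: tetrabutylammonium dichlorobromate CCCC[N+](CCCC)(CCCC)CCCC.[Cl-].ClBr
Why: Electrophilic anti bromochlorination followed by the diaxial-to-diequatorial 1,2-dihalide rearrangement known from steroid dibromides: Br+ adds to both faces, the bromonium ion on the face syn to the C1' substituent is opened from the opposite face either at C4' (giving 12 directly) or, following the Fürst–Plattner rule, at C3' (giving 11), and on warming in a polar solvent 11 passes through the same bromonium chloride ion pair to 12, which has Cl on the tertiary carbon and both halogens equatorial, while the adduct from the other face (expected to be about half of the material) is removed by chromatography.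

Step 7
Reactants: 12 (3R,5R)-5-bromo-3-[(1S,3S,4S)-3-bromo-4-chloro-4-methylcyclohexyl]-3-hydroxy-6,6-dimethyloxan-2-one
Product: 13 (3R,5R)-5-bromo-3-[(1S,3S,4S)-3-bromo-4-chloro-4-methylcyclohexyl]-6,6-dimethyl-2-methylideneoxan-3-ol
Conditions: Cp2TiMe2 (3 equiv), toluene, 75 °C, dark; NaHCO3 aq; Et3N-deactivated SiO2
Reagents that add atoms: dimethyltitanocene C[Ti+2]C.c1cc[cH-]c1.c1cc[cH-]c1
Why: Petasis methylenation: on heating, Cp2TiMe2 loses methane to give Cp2Ti=CH2, which exchanges the lactone C=O for C=CH2 by cycloaddition and cycloreversion under neutral conditions that leave the equatorial C–Br and C–Cl bonds alone, the free OH only consumes one extra equivalent and is released on work-up, no stereocentre is touched, and the double bond cannot move into the ring because C3 is quaternary.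

## Compound list
1 | (S)-(−)-limonene | C=C(C)[C@H]1CCC(C)=CC1 | starting material
2 | {2-[(1S)-4-methylcyclohex-3-en-1-yl]prop-2-en-1-yl}lithium | [Li]CC(=C)[C@H]1CCC(C)=CC1 | intermediate
3 | dimethyl {2-[(1S)-4-methylcyclohex-3-en-1-yl]prop-2-en-1-yl}boronate | COB(OC)CC(=C)[C@H]1CCC(C)=CC1 | intermediate
4 | 2-[(1S)-4-methylcyclohex-3-en-1-yl]prop-2-en-1-ol | OCC(=C)[C@H]1CCC(C)=CC1 | intermediate
5 | [(2R)-2-[(1S)-4-methylcyclohex-3-en-1-yl]oxiran-2-yl]methanol | C1O[C@@]1(CO)[C@H]1CCC(C)=CC1 | intermediate
6 | 2-methylprop-1-enylmagnesium bromide | CC(C)=C[Mg]Br | starting material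
7 | (2R)-5-methyl-2-[(1S)-4-methylcyclohex-3-en-1-yl]hex-4-ene-1,2-diol | CC(C)=CC[C@@](CO)(O)[C@H]1CCC(C)=CC1 | intermediate
8 | (2R)-2-hydroxy-5-methyl-2-[(1S)-4-methylcyclohex-3-en-1-yl]hex-4-enal | CC(C)=CC[C@@](C=O)(O)[C@H]1CCC(C)=CC1 | intermediate
9 | (2R)-2-hydroxy-5-methyl-2-[(1S)-4-methylcyclohex-3-en-1-yl]hex-4-enoic acid | CC(C)=CC[C@@](C(=O)O)(O)[C@H]1CCC(C)=CC1 | intermediate
10 | (3R,5R)-5-bromo-3-hydroxy-6,6-dimethyl-3-[(1S)-4-methylcyclohex-3-en-1-yl]oxan-2-one | O=C1OC(C)(C)[C@H](Br)C[C@@]1(O)[C@H]1CCC(C)=CC1 | intermediate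
11 | (3R,5R)-5-bromo-3-[(1S,3R,4R)-4-bromo-3-chloro-4-methylcyclohexyl]-3-hydroxy-6,6-dimethyloxan-2-one | O=C1OC(C)(C)[C@H](Br)C[C@@]1(O)[C@H]1CC[C@@](C)(Br)[C@H](Cl)C1 | intermediate
12 | (3R,5R)-5-bromo-3-[(1S,3S,4S)-3-bromo-4-chloro-4-methylcyclohexyl]-3-hydroxy-6,6-dimethyloxan-2-one | O=C1OC(C)(C)[C@H](Br)C[C@@]1(O)[C@H]1CC[C@](C)(Cl)[C@@H](Br)C1 | intermediate
13 | (3R,5R)-5-bromo-3-[(1S,3S,4S)-3-bromo-4-chloro-4-methylcyclohexyl]-6,6-dimethyl-2-methylideneoxan-3-ol | C=C1OC(C)(C)[C@H](Br)C[C@@]1(O)[C@H]1CC[C@](C)(Cl)[C@@H](Br)C1 | target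

## Step count and risks
Total step count: 7. Longest linear sequence: 7 steps, from 1.

**Risk 1, step 5 (the proposed new reaction).** It can fail through a low 5R:5S ratio, through 5-exo closure, or through attack of Br+ on the ring alkene. The fallback uses known chemistry and closes the ring through the acyl C–O bond instead. It sets out from 9 and comes back at 10.
- 9 is esterified (MeI, K2CO3, DMF) to the methyl ester F1.
- Only the prenyl alkene is epoxidised, directed by the homoallylic tertiary OH, to give the (S)-epoxide F2. The conditions are Hf(OtBu)4, a chiral bishydroxamic acid ligand and cumene hydroperoxide. The plain version is VO(acac)2/t-BuOOH with separation of the epimers.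
- Li2NiBr4 in THF opens the epoxide by SN2 attack at the secondary carbon, with inversion, to the (4R)-bromohydrin F3.
- Catalytic camphorsulfonic acid in warm benzene closes the δ-lactone with loss of methanol to give 10.

**Risk 2, step 6.** Facial selectivity is absent, so about half of the material is lost as the other diaxial adduct. The interchange of 11 to 12 may also stop at an equilibrium or lose HBr. A realistic yield of 12 is 30–40%. The fallback fixes the face first, through an epoxide, and generates only the required bromonium ion. It sets out from 10 and comes back at 11.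
- The ring alkene is epoxidised on the face anti to the side chain to give the epoxide F4. The catalyst is the matching enantiomer of N,N'-bis(3,5-di-tert-butylsalicylidene)-1,2-cyclohexanediaminomanganese chloride, with mCPBA and N-methylmorpholine N-oxide in CH2Cl2 at −78 °C.
- HBr in AcOH/CH2Cl2 at −20 °C opens F4 at the tertiary carbon, where the Markovnikov and diaxial rules agree, to give the diaxial bromohydrin F5.
- PPh3/N-chlorosuccinimide activates the axial secondary OH, which is expelled by the antiperiplanar bromine.
- Chloride then opens the resulting bromonium ion to give 11 together with 12. Heating as in step 6 completes the conversion.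

**Risk 3, step 7.** The lactone carbonyl is flanked by a quaternary carbinol bearing a free OH. Methylenation may therefore be slow, and the titanium alkoxide may interfere. The fallback replaces carbonyl methylenation by addition and elimination. It sets out from 12 and comes back at 13.
- MeLi (2.2 equiv, THF, −78 °C, quench at low temperature) adds once to the lactone to give the methyl hemiketal F6 as an anomer mixture.
- (CF3CO)2O/pyridine at 0 °C dehydrates F6. The only possible direction is the exocyclic one, as in exo-glycal syntheses, and this gives 13.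

## Further compounds
F1 | step 5 | methyl (2R)-2-hydroxy-5-methyl-2-[(1S)-4-methylcyclohex-3-en-1-yl]hex-4-enoate | CC(C)=CC[C@@](C(=O)OC)(O)[C@H]1CCC(C)=CC1
F2 | step 5 | methyl (2R)-3-[(2S)-3,3-dimethyloxiran-2-yl]-2-hydroxy-2-[(1S)-4-methylcyclohex-3-en-1-yl]propanoate | CC1(C)O[C@H]1C[C@@](C(=O)OC)(O)[C@H]1CCC(C)=CC1
F3 | step 5 | methyl (2R,4R)-4-bromo-2,5-dihydroxy-5-methyl-2-[(1S)-4-methylcyclohex-3-en-1-yl]hexanoate | CC(C)(O)[C@H](Br)C[C@@](C(=O)OC)(O)[C@H]1CCC(C)=CC1
F4 | step 6 | (3R,5R)-5-bromo-3-hydroxy-6,6-dimethyl-3-[(1R,3S,6S)-6-methyl-7-oxabicyclo[4.1.0]heptan-3-yl]oxan-2-one | O=C1OC(C)(C)[C@H](Br)C[C@@]1(O)[C@H]1CC[C@]2(C)O[C@@H]2C1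
F5 | step 6 | (3R,5R)-5-bromo-3-[(1S,3R,4R)-4-bromo-3-hydroxy-4-methylcyclohexyl]-3-hydroxy-6,6-dimethyloxan-2-one | O=C1OC(C)(C)[C@H](Br)C[C@@]1(O)[C@H]1CC[C@@](C)(Br)[C@H](O)C1
F6 | step 7 | (3R,5R)-5-bromo-3-[(1S,3S,4S)-3-bromo-4-chloro-4-methylcyclohexyl]-2,6,6-trimethyloxane-2,3-diol (anomer mixture) | CC1(O)OC(C)(C)[C@H](Br)C[C@@]1(O)[C@H]1CC[C@](C)(Cl)[C@@H](Br)C1
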